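Readings and results are simulated for an exercise, noise included.

A ratio of two rates opened the meeting on this flask, in which solid L is stirred with E. The analyst divided the Z of the autumn run by the Z of the noon run, both read at 5.00 d, so that the elapsed time dropped out and 10.3% over 5.1% gave 2.02.

| flask | L | E | remark | time |
|---|---|---|---|---|
| noon | 0.22 M | 2.8 equiv | run made earlier |  |
| autumn | 0.22 M | 9.7 equiv | run made earlier |  |
| Saturday's | 0.22 M | 2.00 equiv |  | 10 d |
| Tuesday's | 0.22 M | 4.00 equiv |  | 10 d |
| Friday's | 0.22 M | 8.00 equiv |  | 10 d |

- noon (time / d: L / %, Z / %): 0.833: 97.3, 0.4; 1.67: 96.7, 1.5; 2.50: 95.0, 2.0; 3.00: 94.8, 2.4; 4.00: 94.2, 3.1; 5.00: 92.2, 5.1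
- autumn (time / d: L / %, Z / %): 0.417: 98.3, 0.2; 0.625: 98.2, 0.9; 1.04: 97.6, 1.3; 1.67: 96.3, 2.1; 3.00: 92.6, 5.4; 5.00: 88.4, 10.3

(scatter of a reading: 0.3 percentage points)

- as a solid, counted per litre of solution: L
- at the start none of L is in solution
- what has only dissolved of L counts as not reacted

1. part of the L that has reacted (what has only dissolved counts as not reacted) at the end, Saturday's
2. part of the L that has reacted (what has only dissolved counts as not reacted) at the end, Tuesday's
3. part of the L that has reacted (what has only dissolved counts as not reacted) at the end, Friday's
4. what raising the equivalents of E from its lowest to its highest value here does to the part of the L that has reacted (what has only dissolved counts as not reacted) (changes below 5 percentage points count as none) (it rises / no change / it falls)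

Since E had gone up by a factor of 3.46, the analyst named the logarithm of the rate ratio over the logarithm of the E ratio, 0.566, the E-exponent n, the apparent order in E: at one the rate of Z follows E in proportion, at zero E does nothing to it. It is a reading, resting on two figures each good to 0.3 percentage points.

The bench chemist objected to counting as reacted whatever is missing from the L column. At noon, L and Z fall short of the charge by 2.3 points at the first reading and 2.7 points at the last, while Z climbs from 0.4% to 5.1%. She took that gap for dissolved L, which counts as unreacted, and the meeting agreed to count Z.

The chair noted that Z climbs roughly straight in both runs, with L still at 92.2% in the noon run. He therefore scaled the noon Z by time, from 5.00 d to 10 d, and by the E ratio raised to n. That gave 8.43% for Saturday's, 12.5% for Tuesday's and 18.5% for Friday's, a rise of 10 points against the margin of 5 points.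

The forecast gave 11%, 15.5% and 21%, higher than the meeting's figures, and said it rises, holding that “the rate stays roughly constant while solid remains”.

The flask gave 8.27%, 13.5% and 19.6%: it rises, by 11 points.

    J + E ⇌ Q + Z (K = 1.40, k = 4.87 × 10⁻⁴ L mol⁻¹ min⁻¹)
    E + Q ⇌ G, settled at all times (K = 30.4 L mol⁻¹)
    L ⇌ J, rate k3*(cs3 - [J]) while solid is left; crystals form when [J] > cs3 (solubility = 9.10 mM, k = 5.90 × 10⁻⁴ min⁻¹)

Raised to n, the step in E from Saturday's to Friday's, a factor of 4.00, gives a ratio of 2.19; the flask's is 2.37. In Saturday's at 3.74 d, J, the dissolved L, has a half-life of 2.3 d by the forward step with E, against a half-life of 0.816 d for its shortfall below solubility under dissolving, which is quicker by a factor of 2.82. J is then made 1.06 times as fast as it is used up, and in Saturday's it stands at 3.05% at 5.00 d and 3.10% at 10.0 d. In a neighbour flask, Saturday's with 5.00 equiv of E, n takes Tuesday's 13.5% to 15.3%, and that flask holds 15.4% of Z.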